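Ring B (C5–C10, labdane numbering) is closed last, through the C9–C10 bond. The feature exploited is its C7=C8 alkene flanked by C9 and quaternary C10, the footprint of a cation cascade. Ring A is bought with C5 set, as (S)-α-ionone; its side chain is extended by carboalumination and Negishi coupling to a monocyclic dienyne with a C1=C10 ring alkene and an E-C8=C9 alkene. Protonation at C1 gives the C10 cation, C9 adds through a chair, and loss of the C7 proton ends the step: one operation forms ring B, relays C10 and C9 from C5 with trans fusion, and places the C7=C8 alkene.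

Key step: step 6

Remark on the chemistry: (S)-(−)-α-ionone is taken as a purchasable single enantiomer; all intermediates carry labdane atom numbers (ring A = C1–C5 and C10, ring B = C5–C10).

Step 1
Reactants: 1 (S)-α-ionone [(S,E)-4-(2,6,6-trimethylcyclohex-2-en-1-yl)but-3-en-2-one]
Product: 3 (S)-dihydro-α-ionone [(S)-4-(2,6,6-trimethylcyclohex-2-en-1-yl)butan-2-one], via triethylsilyl enol ether 2 (not isolated)
Conditions: Et3SiH, RhCl(PPh3)3 (cat.), PhH, 50 °C; then 1 M HCl, THF, 0 °C
Reagents that add atoms: none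
Why: Rhodium-catalysed 1,4-hydrosilylation of the enone and hydrolysis of the silyl enol ether (conjugate reduction) should reduce only the conjugated C=C under neutral conditions, leaving the hindered ring alkene and the doubly allylic C5 centre untouched; no new stereocentre.

Step 2
Reactants: 3 (S)-dihydro-α-ionone
Product: 5 (S)-6-(but-3-yn-1-yl)-1,5,5-trimethylcyclohex-1-ene, via enol phosphate 4 (not isolated)
Conditions: LiN(i-Pr)2 (1.1 equiv), THF, −78 °C; ClP(O)(OEt)2, −78 °C to rt; LiN(i-Pr)2 (2.3 equiv), −78 °C to rt; H2O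
Reagents that add atoms: none
Why: Negishi methyl ketone to terminal alkyne conversion: kinetic deprotonation at the methyl group, O-phosphorylation and base-induced elimination of diethyl phosphate should give the alkyne, while the remote, non-acidic C5 centre is not touched.

Step 3
Reactants: 5 (S)-6-(but-3-yn-1-yl)-1,5,5-trimethylcyclohex-1-ene
Product: 7 (S)-6-[(E)-4-iodo-3-methylbut-3-en-1-yl]-1,5,5-trimethylcyclohex-1-ene, via alkenylalane 6 (not isolated)
Conditions: Me3Al (2 equiv), Cp2ZrCl2 (0.25 equiv), CH2Cl2, rt; then I2, THF, −30 to 0 °C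
Reagents that add atoms: trimethylaluminium, C[Al](C)C; iodine, II
Why: Negishi zirconium-catalysed carboalumination adds methyl and aluminium syn across the terminal alkyne with aluminium at the terminus, and iodinolysis with retention should give the E-iodide (C8=C9 geometry); the trisubstituted ring alkene is inert.

Step 4
Reactants: 7 (S)-6-[(E)-4-iodo-3-methylbut-3-en-1-yl]-1,5,5-trimethylcyclohex-1-ene; 8 (4-bromobut-1-yn-1-yl)trimethylsilane
Product: 10 trimethyl[(E)-6-methyl-8-((S)-2,6,6-trimethylcyclohex-2-en-1-yl)oct-5-en-1-yn-1-yl]silane, via alkylzinc bromide 9 (not isolated)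
Conditions: 8, Zn dust, I2 (cat.), N,N-dimethylacetamide, 80 °C; then 7, Pd(PPh3)4 (5 mol%), THF, rt to 50 °C
Reagents that add atoms: none
Why: Negishi cross-coupling of a homopropargylic alkylzinc with an alkenyl iodide should form the C9–C11 bond with retention of the E geometry; zinc insertion tolerates the silylalkyne.

Step 5
Reactants: 10 trimethyl[(E)-6-methyl-8-((S)-2,6,6-trimethylcyclohex-2-en-1-yl)oct-5-en-1-yn-1-yl]silane
Product: 11 (S)-1,5,5-trimethyl-6-[(E)-3-methyloct-3-en-7-yn-1-yl]cyclohex-1-ene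
Conditions: K2CO3 (cat.), MeOH, rt
Reagents that add atoms: none
Why: Base-catalysed protodesilylation (methanolysis of the alkynylsilane) should free the terminal alkyne without touching the alkenes.

Step 6
Reactants: 11 (S)-1,5,5-trimethyl-6-[(E)-3-methyloct-3-en-7-yn-1-yl]cyclohex-1-ene
Product: 12 (5S,9S,10S)-15,16-dinorlabd-7-en-13-yne [(4aS,5S,8aS)-5-(but-3-yn-1-yl)-1,1,4a,6-tetramethyl-1,2,3,4,4a,5,8,8a-octahydronaphthalene]
Conditions: SnCl4, CF3CO2H, CH2Cl2, −78 °C; then pyridine, aq. NaHCO3
Reagents that add atoms: none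
Why: SnCl4-activated CF3CO2H protonates the trisubstituted C1=C10 ring alkene at C1 to give the tertiary C10 cation, C9 of the E-C8=C9 alkene adds to it through a chair-like transition state, and the tertiary C8 cation loses the axial C7 proton (an exocyclic C8=C17 isomer would re-enter by reprotonation) to leave the C7=C8 alkene. The closest known reaction type is the proton-initiated cation–olefin cyclization of α-monocyclic (α-cyclogeranyl-type) terpenoid precursors, the second stage of stepwise biomimetic polyene cyclizations. Ring B closes in the 6-endo-trig mode at the C8=C9 alkene. C10 is controlled by the bought C5 centre: with the C5 tether equatorial on ring A, C9 bonds to the face of C10 opposite to C6, which gives the trans ring fusion with the C10 methyl anti to H-5; C9 is controlled by the E geometry of C8=C9, which keeps C11 equatorial in the chair so that H-9 ends anti to the C10 methyl. The step needs ring closure to outrun loss of the C5 proton from the C10 cation (which would erase C5) and needs the alkyne to stay out; the first is secured by −78 °C, a non-basic counter-ion and an alkene tethered for six-membered ring closure, the second by the fact that a terminal alkyne could add only via a bent cyclohexenyl or a primary vinyl cation.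

Step 7
Reactants: 12 (5S,9S,10S)-15,16-dinorlabd-7-en-13-yne
Product: 15 (5S,9S,10S,13E)-labda-7,13-dien-15-ol, via alkenylalane 13 (not isolated), via lithium alanate 14 (not isolated)
Conditions: Me3Al (2.5 equiv), Cp2ZrCl2 (0.3 equiv), CH2Cl2, rt; volatiles removed; n-BuLi, hexane/THF, −78 to 0 °C; (CH2O)n, THF, rt; aq. NH4Cl
Reagents that add atoms: trimethylaluminium, C[Al](C)C; formaldehyde (as paraformaldehyde), C=O
Why: Zirconium-catalysed carboalumination (syn, aluminium at the terminus) followed by hydroxymethylation of the derived alanate with retention (Negishi allylic alcohol synthesis) should set the 13E alkene; the trisubstituted C7=C8 alkene does not react.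

Step 8
Reactants: 15 (5S,9S,10S,13E)-labda-7,13-dien-15-ol; 16 Meldrum's acid (2,2-dimethyl-1,3-dioxane-4,6-dione)
Product: 17 3-{[(5S,9S,10S,13E)-labda-7,13-dien-15-yl]oxy}-3-oxopropanoic acid (CNP0279336.1)
Conditions: 16 (1.1 equiv), toluene, 100 °C
Reagents that add atoms: none
Why: Ring-opening acylation of the primary allylic alcohol by Meldrum's acid with loss of acetone should give the malonic half-ester directly under neutral conditions, so no protecting group is needed and no stereocentre is touched.

Compound list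
1 | (S)-α-ionone, (S,E)-4-(2,6,6-trimethylcyclohex-2-en-1-yl)but-3-en-2-one | CC1=CCCC(C)(C)[C@@H]1/C=C/C(C)=O | starting material
2 | triethyl{[(S)-4-(2,6,6-trimethylcyclohex-2-en-1-yl)but-2-en-2-yl]oxy}silane (enol ether geometry undefined) | CC1=CCCC(C)(C)[C@@H]1CC=C(C)O[Si](CC)(CC)CC | intermediate
3 | (S)-dihydro-α-ionone, (S)-4-(2,6,6-trimethylcyclohex-2-en-1-yl)butan-2-one | CC1=CCCC(C)(C)[C@@H]1CCC(C)=O | intermediate
4 | diethyl (S)-4-(2,6,6-trimethylcyclohex-2-en-1-yl)but-1-en-2-yl phosphate | CC1=CCCC(C)(C)[C@@H]1CCC(=C)OP(=O)(OCC)OCC | intermediate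
5 | (S)-6-(but-3-yn-1-yl)-1,5,5-trimethylcyclohex-1-ene | CC1=CCCC(C)(C)[C@@H]1CCC#C | intermediate
6 | dimethyl[(E)-2-methyl-4-((S)-2,6,6-trimethylcyclohex-2-en-1-yl)but-1-en-1-yl]alane | CC1=CCCC(C)(C)[C@@H]1CC/C(C)=C/[Al](C)C | intermediate
7 | (S)-6-[(E)-4-iodo-3-methylbut-3-en-1-yl]-1,5,5-trimethylcyclohex-1-ene | CC1=CCCC(C)(C)[C@@H]1CC/C(C)=C/I | intermediate
8 | (4-bromobut-1-yn-1-yl)trimethylsilane | C[Si](C)(C)C#CCCBr | starting material
9 | [4-(trimethylsilyl)but-3-yn-1-yl]zinc bromide | C[Si](C)(C)C#CCC[Zn]Br | intermediate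
10 | trimethyl[(E)-6-methyl-8-((S)-2,6,6-trimethylcyclohex-2-en-1-yl)oct-5-en-1-yn-1-yl]silane | CC1=CCCC(C)(C)[C@@H]1CC/C(C)=C/CCC#C[Si](C)(C)C | intermediate
11 | (S)-1,5,5-trimethyl-6-[(E)-3-methyloct-3-en-7-yn-1-yl]cyclohex-1-ene | CC1=CCCC(C)(C)[C@@H]1CC/C(C)=C/CCC#C | intermediate
12 | (5S,9S,10S)-15,16-dinorlabd-7-en-13-yne | CC1=CC[C@H]2C(C)(C)CCC[C@]2(C)[C@H]1CCC#C | intermediate
13 | dimethyl[(5S,9S,10S,13E)-15-norlabda-7,13-dien-14-yl]alane | CC1=CC[C@H]2C(C)(C)CCC[C@]2(C)[C@H]1CC/C(C)=C/[Al](C)C | intermediate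
14 | lithium butyl(dimethyl)[(5S,9S,10S,13E)-15-norlabda-7,13-dien-14-yl]aluminate | CC1=CC[C@H]2C(C)(C)CCC[C@]2(C)[C@H]1CC/C(C)=C/[Al-](C)(C)CCCC.[Li+] | intermediate
15 | (5S,9S,10S,13E)-labda-7,13-dien-15-ol | CC1=CC[C@H]2C(C)(C)CCC[C@]2(C)[C@H]1CC/C(C)=C/CO | intermediate
16 | Meldrum's acid, 2,2-dimethyl-1,3-dioxane-4,6-dione | CC1(C)OC(=O)CC(=O)O1 | starting material
17 | 3-{[(5S,9S,10S,13E)-labda-7,13-dien-15-yl]oxy}-3-oxopropanoic acid | CC1=CC[C@H]2C(C)(C)CCC[C@]2(C)[C@H]1CC/C(C)=C/COC(=O)CC(=O)O | target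

Total step count: 8. Longest linear sequence: 8 steps (1 to 17; 8 and 16 are purchased).

Steps most likely to fail

Step 6. The C10 cation may lose the C5 proton before ring closure, which would erode enantiopurity through the tetrasubstituted C5=C10 alkene. The terminating proton loss may also be unselective, or the C8 cation may engage the alkyne. The fallback inverts the order of ring closure and chain extension, so that ring B is closed on a chain ending in an inert sulfonate and the alkyne is introduced afterwards by SN2. It sets out from 5. Carboalumination as in step 3 gives 6, and n-BuLi converts this into lithium butyl(dimethyl)[(E)-2-methyl-4-((S)-2,6,6-trimethylcyclohex-2-en-1-yl)but-1-en-1-yl]aluminate F1. Oxirane opens to (S,E)-4-methyl-6-(2,6,6-trimethylcyclohex-2-en-1-yl)hex-3-en-1-ol F2, and TsCl/pyridine gives its 4-methylbenzenesulfonate F3. SnCl4/CF3CO2H in CH2Cl2 at −78 °C should then close ring B to (5S,9S,10S)-13,14,15,16-tetranorlabd-7-en-12-yl 4-methylbenzenesulfonate F4. This tosylate is expected to crystallise, so that alkene isomers and the minor enantiomer can be removed. LiC≡CH·H2NCH2CH2NH2 in DMSO displaces the tosylate, and the route is rejoined at 12.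

Step 7. Carbometalation of the alkyne next to the bulky decalin may be incomplete, or the alkenylaluminium may be protonated before hydroxymethylation. The fallback replaces carbometalation by olefination and sets out from 12. NaAuCl4-catalysed hydration (MeOH/H2O, 65 °C) should give (5S,9S,10S)-14,15-dinorlabd-7-en-13-one F5. Horner–Wadsworth–Emmons reaction with (EtO)2P(O)CH2CO2Et/NaH in THF should give ethyl (5S,9S,10S,13E)-labda-7,13-dien-15-oate F6, with the Z isomer removed by chromatography. i-Bu2AlH in CH2Cl2 at −78 °C reduces the ester, and the route is rejoined at 15.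

Step 4. Zinc insertion may be sluggish, the alkylzinc may be protonated, or β-hydride elimination and homocoupling may compete at palladium. The fallback forms the C11–C12 bond by allylic substitution in place of the C9–C11 cross-coupling and sets out from 5. Carboalumination as in step 3 gives 6, which is acylated directly with ClCO2Et to ethyl (S,E)-3-methyl-5-(2,6,6-trimethylcyclohex-2-en-1-yl)pent-2-enoate F7. i-Bu2AlH gives (S,E)-3-methyl-5-(2,6,6-trimethylcyclohex-2-en-1-yl)pent-2-en-1-ol F8, and CBr4/PPh3 gives (S)-6-[(E)-5-bromo-3-methylpent-3-en-1-yl]-1,5,5-trimethylcyclohex-1-ene F9. Alkylation of LiCH2C≡CSiMe3 (THF, −78 °C) with F9 rejoins the route at 10.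

Further compounds
F1 | step 6 | lithium butyl(dimethyl)[(E)-2-methyl-4-((S)-2,6,6-trimethylcyclohex-2-en-1-yl)but-1-en-1-yl]aluminate | CC1=CCCC(C)(C)[C@@H]1CC/C(C)=C/[Al-](C)(C)CCCC.[Li+]
F2 | step 6 | (S,E)-4-methyl-6-(2,6,6-trimethylcyclohex-2-en-1-yl)hex-3-en-1-ol | CC1=CCCC(C)(C)[C@@H]1CC/C(C)=C/CCO
F3 | step 6 | (S,E)-4-methyl-6-(2,6,6-trimethylcyclohex-2-en-1-yl)hex-3-en-1-yl 4-methylbenzenesulfonate | CC1=CCCC(C)(C)[C@@H]1CC/C(C)=C/CCOS(=O)(=O)c1ccc(C)cc1
F4 | step 6 | (5S,9S,10S)-13,14,15,16-tetranorlabd-7-en-12-yl 4-methylbenzenesulfonate | CC1=CC[C@H]2C(C)(C)CCC[C@]2(C)[C@H]1CCOS(=O)(=O)c1ccc(C)cc1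
F5 | step 7 | (5S,9S,10S)-14,15-dinorlabd-7-en-13-one | CC1=CC[C@H]2C(C)(C)CCC[C@]2(C)[C@H]1CCC(C)=O
F6 | step 7 | ethyl (5S,9S,10S,13E)-labda-7,13-dien-15-oate | CC1=CC[C@H]2C(C)(C)CCC[C@]2(C)[C@H]1CC/C(C)=C/C(=O)OCC
F7 | step 4 | ethyl (S,E)-3-methyl-5-(2,6,6-trimethylcyclohex-2-en-1-yl)pent-2-enoate | CC1=CCCC(C)(C)[C@@H]1CC/C(C)=C/C(=O)OCC
F8 | step 4 | (S,E)-3-methyl-5-(2,6,6-trimethylcyclohex-2-en-1-yl)pent-2-en-1-ol | CC1=CCCC(C)(C)[C@@H]1CC/C(C)=C/CO
F9 | step 4 | (S)-6-[(E)-5-bromo-3-methylpent-3-en-1-yl]-1,5,5-trimethylcyclohex-1-ene | CC1=CCCC(C)(C)[C@@H]1CC/C(C)=C/CBr
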